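The closed, stirred vessel holds G, J and the two catalysts L and D, and the Z in it stops rising within the readings.

| flask | G | J | L | D | remark | time |
|---|---|---|---|---|---|---|
| summer | 36 mM | 28.8 mM | 0.72 mM | 61 µM | the very flask that is asked about, followed so far |  |
| dawn | 36 mM | 19 mM | 0.72 mM | 61 µM | run made earlier |  |
| flask | 36 mM | 28.8 mM | 0.72 mM | 61 µM |  | 8.0 h |

summer run (percent of the G charged)

| time / h | Z / % | G / % |
|---|---|---|
| 0.500 | 8.7 | 85.5 |
| 1.50 | 12.9 | 83.8 |
| 3.00 | 17.0 | 83.5 |
| 4.00 | 17.6 | 83.3 |
| 6.00 | 13.8 | 84.6 |
| 8.00 | 15.4 | 84.8 |

dawn run (percent of the G charged)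

| time / min | Z / % | G / % |
|---|---|---|
| 15.0 | 3.9 | 84.5 |
| 30.0 | 6.4 | 83.8 |
| 50.0 | 10.2 | 81.3 |
| 60.0 | 11.1 | 81.3 |
| 80.0 | 13.1 | 81.8 |
| 90.0 | 12.7 | 81.5 |

(standard deviation of a reading: 1 percentage point)

- south-west: change nothing and wait 4.0 h more
- south: at 8.0 h take out 90% of the Z then present, then wait 4.0 h
- south-east: at 8.0 h add L, 100% of the amount charged, then wait 4.0 h
- north-west: at 8.0 h add J, 50.0% of the amount charged, then wait 4.0 h

1. Z, in percent of the G first charged, at 8.0 h
2. the remedy with the largest gain of Z, or "none" below 2 percentage points (south-west / south / south-east / north-west / none)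
3. Z present, with what was taken out counted in, in percent of the G first charged, after south-west
4. Z present, with what was taken out counted in, in percent of the G first charged, after south-east

- removed Z is counted in
- "the catalyst" is L with its forms; D is a second catalyst
- additions bring no volume worth counting

Turned round, the question asks what must hold in the summer flask for waiting, taking out Z or adding J to pay. Waiting needs G still falling, yet G reads 83.5% at 3.00 h and 84.8% at 8.00 h, no fall beyond the scatter of 1 percentage point. Taking out Z needs G to answer to Z, yet up to 3.00 h Z rose by 8.3 points from its first reading while G fell by 2 points. J is the limiting reagent by charge, 28.8 mM against 36 mM of G, but adding it needs J to be running short, yet at one J per Z the last reading of Z has used 5.54 mM of 28.8 mM.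

Fresh L remains. The last G readings of the summer flask give 15.8% for the burst share, the part of the G present that one charge of L turns over before turnover stops. Z reaches that level by 3.00 h, sooner than the further 4.0 h, so this reckoning puts Z at 8.0 h near f. A first round gives a second charge another f. Going round once more, that charge meets 84.2% of the G, so, taking the burst as a share of the G present, the gain is 13 points, clear of the 2 points margin, and Z reaches 29.0%.

The forecast gives 15.8%, south-east, 15.9% after waiting and 29% after adding L: “Fresh L should give another burst”.

The flask gives 16.1%, 16.1% after waiting and 30.1% by south-east, a gain of 14 points against the 13 points reckoned from f.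

    L → X (k = 0.00140 s⁻¹)
    J + D + E → D + Z (k = 288 M⁻² s⁻¹)
    G + L ⇌ L + E (K = 0.640, k = 0.586 M⁻¹ s⁻¹)
    J + L → Q (k = 0.0256 M⁻¹ s⁻¹)

At the charged c(J), L has a half-life of 5.41 min against its two losses, shorter than the 0.84 h half-life of G by the forward step at 0.0787 h, and in this flask the burst share f stays a minor part of the G. The gain by fresh L stands on f, and f moves with J: the neighbour flask with 120 mM of J keeps 91% of its G, so its f is 8.61%, and its Z stands at 8.61%.

The readings stem from a simulated flask on assumed constants, noise included.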